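## Retrosynthetic overview
1. Target 24 comes from exo-face hydrogenation of the α-methylene ketone 23. That ketone comes from Eschenmoser methylenation of 22, and 22 from removal of the C1 ketone of 20.
2. Core 20 (spiro-δ-lactone plus bicyclo[3.2.1]octan-6-one) forms in one pot by an oxa-Michael / Michael / Weinreb-acylation cascade. It joins the α-methylene ketone 13 (ring A plus the THF methyl acetal) to the cyclohexene acid 19 (ring C plus the ring-D precursor).
3. Ring A, C4/C5 and the cis-fused THF come from an organocatalytic desymmetrising enamine Michael of dienone aldehyde 7, followed by Baeyer–Villiger deformylation and methanolysis to the methyl acetal. C20 is added by hydroxymethylation and dehydration. C13 of acid 19 comes from an organocatalytic malonate Michael to cyclohexenone.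
4. Ring-formation order: ring A plus THF (step 7), then ring C (steps 13–16), then spirolactone, C10/C9/C8 and ring D in one pot (step 17).

Assumptions: 15 is purchased (or made in one step from methyl malonyl chloride and HN(OMe)Me·HCl). The catalyst enantiomers are those that give the antipode shown. The target's endo 16-methyl (C16–H exo) is taken to arise from exo-face hydrogenation.

## Route

**Step 1**
Reactants: 1 methyl 1,4-dioxaspiro[4.5]decane-8-carboxylate
Product: 2 methyl 8-methyl-1,4-dioxaspiro[4.5]decane-8-carboxylate
Conditions: LDA, THF, −78 °C; then MeI, −78 → 0 °C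
Reagents that add atoms: methyl iodide, CI
Why: Ester-enolate α-methylation builds the C4 quaternary carbon; the product is still achiral.

**Step 2**
Reactants: 2
Product: 3 (8-methyl-1,4-dioxaspiro[4.5]decan-8-yl)methanol
Conditions: LiAlH4, THF, 0 °C
Reagents that add atoms: none
Why: Ester reduction gives the C19 carbinol; the ketal survives hydride.

**Step 3**
Reactants: 3
Product: 4 8-[(allyloxy)methyl]-8-methyl-1,4-dioxaspiro[4.5]decane
Conditions: NaH, allyl bromide, TBAI (cat.), THF, 0 °C → rt
Reagents that add atoms: allyl bromide, C=CCBr
Why: Williamson etherification installs the C19–O tether, which is a masked glycolaldehyde.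

**Step 4**
Reactants: 4
Product: 5 4-[(allyloxy)methyl]-4-methylcyclohexan-1-one
Conditions: 2 M HCl, acetone, rt
Reagents that add atoms: water, O
Why: Acid hydrolysis of the ketal; the allyl ether survives.

**Step 5**
Reactants: 5
Product: 6 4-[(allyloxy)methyl]-4-methylcyclohexa-2,5-dien-1-one
Conditions: IBX (2.5 equiv), DMSO, 80 °C
Reagents that add atoms: none
Why: Nicolaou IBX double dehydrogenation gives the achiral, prochiral cross-conjugated dienone, whose two β-carbons are enantiotopic.

**Step 6**
Reactants: 6
Product: 7 2-[(1-methyl-4-oxocyclohexa-2,5-dien-1-yl)methoxy]acetaldehyde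
Conditions: OsO4 (2.5 mol %), NaIO4 (4 equiv), 2,6-lutidine, dioxane/H2O, rt
Reagents that add atoms: sodium periodate, [Na+].[O-]I(=O)=O (oxygen source)
Why: Lemieux–Johnson cleavage is selective for the electron-rich allyl ether over the electron-poor dienone.

**Step 7**
Reactants: 7
Product: 8 cis-fused 3a-methyl-6-oxo-1,3,3a,6,7,7a-hexahydro-2-benzofuran-1-carbaldehyde (stereo per SMILES; CHO on the convex face)
Conditions: (S)-diphenylprolinol TMS ether (20 mol %), PhCO2H (20 mol %), CHCl3, 4 °C
Reagents that add atoms: none
Why: Enamine-catalysed desymmetrising intramolecular Michael (5-exo) of the glycolaldehyde-ether tether onto the dienone; the catalyst selects the enantiotopic β-carbon and sets C4 and C5, the tether forces the cis ring fusion, and C6 (α to CHO) settles on the convex face.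

**Step 8**
Reactants: 8
Product: 9 formate of the lactol (C6 OCHO; stereo per SMILES)
Conditions: mCPBA (1.5 equiv), NaHCO3, CH2Cl2, 0 °C
Reagents that add atoms: mCPBA, OOC(=O)c1cccc(Cl)c1
Why: Baeyer–Villiger oxidation of an α-alkoxy aldehyde, in which the oxygen-substituted carbon migrates with retention; this excises the extra carbon to give the acylal formate, and the enone is inert to peracid.

**Step 9**
Reactants: 9
Product: 10 methyl acetal enone (C6–OMe on the convex face)
Conditions: PPTS (0.2 equiv), MeOH, 40 °C
Reagents that add atoms: methanol, CO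
Why: Acid-promoted ionisation of the acylal to the oxocarbenium ion and capture by MeOH under anomeric and steric control gives the convex-face methyl acetal of the target.

**Step 10**
Reactants: 10
Product: 11 10-(hydroxymethyl) enone (C10 epimeric mixture)
Conditions: LiHMDS (1.05 equiv), THF, −78 °C; then CH2O (monomeric gas), −78 → −40 °C
Reagents that add atoms: formaldehyde, C=O
Why: The enone has only one enolisable position (C10), so regiospecific aldol hydroxymethylation installs C20.

**Step 11**
Reactants: 11
Product: 12 saturated ketone 10-(hydroxymethyl) (C10 epimeric mixture)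
Conditions: H2 (1 atm), 10% Pd/C, EtOAc, rt
Reagents that add atoms: none
Why: Hydrogenation of the ring-A enone C=C removes the second acceptor that would otherwise intercept the cascade by double Michael addition.

**Step 12**
Reactants: 12
Product: 13 α-methylene ketone (C10=C20H2; stereo at C4, C5, C6 per SMILES)
Conditions: MsCl, Et3N, CH2Cl2, 0 °C; then DBU, rt
Reagents that add atoms: none
Why: Mesylation then E1cB elimination gives the exocyclic enone, which removes the C10 epimer issue and is the oxa-Michael acceptor for step 17.

**Step 13**
Reactants: 14 cyclohex-2-en-1-one; 15 methyl 3-[methoxy(methyl)amino]-3-oxopropanoate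
Product: 16 methyl 3-[methoxy(methyl)amino]-3-oxo-2-[(1R/S-defined at C13)-3-oxocyclohexyl]propanoate (malonate carbon epimeric)
Conditions: 9-amino-9-deoxy-epi-dihydroquinidine (20 mol %), TFA (40 mol %), toluene, rt
Reagents that add atoms: none
Why: Primary-amine/Brønsted-acid organocatalytic enone Michael addition sets C13; the malonate carbon is epimerisable and becomes CH2 in the next step.

**Step 14**
Reactants: 16
Product: 17 N-methoxy-N-methyl-2-(3-oxocyclohexyl)acetamide (C13 as in SMILES)
Conditions: LiCl, H2O, DMSO, 140 °C
Reagents that add atoms: none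
Why: Krapcho demethoxycarbonylation removes the methyl ester chemoselectively and leaves the Weinreb amide.

**Step 15**
Reactants: 17
Product: 18 cyclohexenyl triflate (C8–OTf, C8=C9)
Conditions: KHMDS, THF, −78 °C; then PhNTf2
Reagents that add atoms: PhNTf2, O=S(=O)(C(F)(F)F)N(c1ccccc1)S(=O)(=O)C(F)(F)F
Why: Kinetic ketone enolisation, away from the C13 substituent, then O-triflation; the Weinreb amide is untouched. The minor regioisomer is removed by chromatography.

**Step 16**
Reactants: 18
Product: 19 (C13 as in SMILES) 5-[2-(methoxy(methyl)amino)-2-oxoethyl]cyclohex-1-ene-1-carboxylic acid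
Conditions: Pd(PPh3)4 (5 mol %), LiCl, n-Bu3N, CO (1 atm), DMF/H2O, 60 °C
Reagents that add atoms: carbon monoxide, [C-]#[O+]; water, O
Why: Cacchi-type Pd-catalysed hydroxycarbonylation of the vinyl triflate gives the acid that will act as the lactone oxygen nucleophile.

**Step 17**
Reactants: 13 α-methylene ketone; 19 acid
Product: 20 spirolactone/bicyclo[3.2.1]octanone core (C8, C9, C10 set; stereo per SMILES)
Conditions: KOt-Bu (2.5 equiv), THF/DMPU, −20 → 25 °C; then aq NH4Cl
Reagents that add atoms: none (MeNHOMe is lost)
Why: Proposed new method: the carboxylate adds (oxa-Michael) to C20 of the exocyclic enone, giving the thermodynamic C10 enolate already tethered through the new ester. That enolate adds 6-endo to C9 of the cyclohexene carboxylate from the face anti to the axial C19/C6 bridge, forming the spiro quaternary C10 and the δ-lactone. The resulting lactone enolate is then acylated 5-exo by the tethered Weinreb amide on the C13-side axial face, forming the C8 quaternary centre and ring D, with proton transfer from C16 as the thermodynamic sink. The closest known reactions are tandem Michael–Claisen (Michael-initiated ring-closure) annulations and oxa-Michael/Michael dominoes. The cascade diverts if the carboxylate retro-adds from the enolate before the C–C Michael occurs.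

**Step 18**
Reactants: 20
Product: 21 C1 tosylhydrazone
Conditions: TsNHNH2, MeOH, 60 °C (no acid)
Reagents that add atoms: p-toluenesulfonyl hydrazide, Cc1ccc(cc1)S(=O)(=O)NN
Why: The C1 ketone is far less hindered than the C15 ketone, which is flanked by quaternary C8; the neutral conditions spare the methyl acetal.

**Step 19**
Reactants: 21
Product: 22 C1-deoxygenated ketone (ring A saturated, C16H2)
Conditions: catecholborane, CHCl3, 0 °C → rt; then NaOAc·3H2O, 60 °C
Reagents that add atoms: none
Why: Kabalka reduction of the tosylhydrazone via the diazene gives CH2 without touching the lactone or acetal.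

**Step 20**
Reactants: 22
Product: 23 C15 α-methylene ketone
Conditions: LDA, THF, −78 °C; Me2N+=CH2 I−; then MeI; then DBU, rt
Reagents that add atoms: Eschenmoser's salt, C=[N+](C)C.[I-]
Why: Only C16 is enolisable (C8 is quaternary), so Mannich reaction, quaternisation and elimination install the exocyclic methylene regiospecifically.

**Step 21**
Reactants: 23
Product: 24 ludongnin I
Conditions: H2 (1 atm), 10% Pd/C, EtOAc, rt
Reagents that add atoms: none
Why: Catalytic hydrogenation delivers H to the convex exo face of the exocyclic enone, so the new methyl ends up endo, as in the target; the lactone, ketone and acetal are unaffected.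

## Compound list
1 | methyl 1,4-dioxaspiro[4.5]decane-8-carboxylate | COC(=O)C1CCC2(CC1)OCCO2 | starting material
2 | methyl 8-methyl-1,4-dioxaspiro[4.5]decane-8-carboxylate | COC(=O)C1(C)CCC2(CC1)OCCO2 | intermediate
3 | (8-methyl-1,4-dioxaspiro[4.5]decan-8-yl)methanol | OCC1(C)CCC2(CC1)OCCO2 | intermediate
4 | 8-[(allyloxy)methyl]-8-methyl-1,4-dioxaspiro[4.5]decane | C=CCOCC1(C)CCC2(CC1)OCCO2 | intermediate
5 | 4-[(allyloxy)methyl]-4-methylcyclohexan-1-one | C=CCOCC1(C)CCC(=O)CC1 | intermediate
6 | 4-[(allyloxy)methyl]-4-methylcyclohexa-2,5-dien-1-one | C=CCOCC1(C)C=CC(=O)C=C1 | intermediate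
7 | 2-[(1-methyl-4-oxocyclohexa-2,5-dien-1-yl)methoxy]acetaldehyde | O=CCOCC1(C)C=CC(=O)C=C1 | intermediate
8 | cis-3a-methyl-6-oxo-hexahydro-2-benzofuran-1-carbaldehyde | O=C[C@H]1OC[C@]2(C)C=CC(=O)C[C@H]12 | intermediate
9 | lactol formate | O=CO[C@H]1OC[C@]2(C)C=CC(=O)C[C@H]12 | intermediate
10 | methyl acetal enone | CO[C@H]1OC[C@]2(C)C=CC(=O)C[C@H]12 | intermediate
11 | 10-(hydroxymethyl) enone (C10 epimers) | CO[C@H]1OC[C@]2(C)C=CC(=O)C(CO)[C@H]12 | intermediate
12 | saturated 10-(hydroxymethyl) ketone (C10 epimers) | CO[C@H]1OC[C@]2(C)CCC(=O)C(CO)[C@H]12 | intermediate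
13 | α-methylene ketone | CO[C@H]1OC[C@]2(C)CCC(=O)C(=C)[C@H]12 | intermediate
14 | cyclohex-2-en-1-one | O=C1C=CCCC1 | starting material
15 | methyl 3-[methoxy(methyl)amino]-3-oxopropanoate | COC(=O)CC(=O)N(C)OC | starting material
16 | malonate Michael adduct (malonate C epimeric) | COC(=O)C(C(=O)N(C)OC)[C@@H]1CCCC(=O)C1 | intermediate
17 | keto Weinreb amide | CON(C)C(=O)C[C@@H]1CCCC(=O)C1 | intermediate
18 | cyclohexenyl triflate | CON(C)C(=O)C[C@@H]1CCC=C(OS(=O)(=O)C(F)(F)F)C1 | intermediate
19 | cyclohexene carboxylic acid Weinreb amide | CON(C)C(=O)C[C@@H]1CCC=C(C(=O)O)C1 | intermediate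
20 | cascade product (spirolactone bicyclo[3.2.1]octanone, C1 ketone) | CO[C@H]1OC[C@]2(C)CCC(=O)[C@]3(COC(=O)[C@@]45C[C@@H](CC[C@H]43)CC5=O)[C@H]12 | intermediate
21 | C1 tosylhydrazone | CO[C@H]1OC[C@]2(C)CCC(=NNS(=O)(=O)c3ccc(C)cc3)[C@]3(COC(=O)[C@@]45C[C@@H](CC[C@H]43)CC5=O)[C@H]12 | intermediate
22 | C1-deoxygenated ketone | CO[C@H]1OC[C@]2(C)CCC[C@]3(COC(=O)[C@@]45C[C@@H](CC[C@H]43)CC5=O)[C@H]12 | intermediate
23 | α-methylene ketone | CO[C@H]1OC[C@]2(C)CCC[C@]3(COC(=O)[C@@]45C[C@@H](CC[C@H]43)C(=C)C5=O)[C@H]12 | intermediate
24 | ludongnin I | CO[C@H]1OC[C@]2(C)CCC[C@]3(COC(=O)[C@@]45C[C@@H](CC[C@H]43)[C@@H](C)C5=O)[C@H]12 | target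

**Total step count:** 21
**Longest linear sequence:** 17 steps (1→…→12→13, then step 17, then steps 18–21)

## Three steps most likely to fail
1. **Step 17 (proposed new cascade).** The carboxylate can retro-add from the enolate before the slow 6-endo C–C Michael onto the trisubstituted enoate, and the acylation is a quaternary Claisen.
 Fallback (known chemistry): Steglich esterification of 12 with 19, then the C10 silyl enol ether and intramolecular Mukaiyama–Michael with catalytic TMSNTf2 to form the spirolactone. Then ketalise C1, do LDA/Weinreb intramolecular acylation to build ring D, and deprotect.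
2. **Steps 18–19 (C1 deoxygenation).** Hydrazone formation next to quaternary C10 is slow, and catecholborane may reduce the C15 ketone.
 Fallback: convert the C1 ketone to the dithiolane (HSCH2CH2SH, Sc(OTf)3), desulfurise with Raney Ni, and re-oxidise any C15 alcohol with DMP.
3. **Step 21 (C16 stereochemistry).** Hydrogenation may give the exo-methyl epimer instead of the endo-methyl one.
 Fallback: conjugate reduction of 23 with L-Selectride at −78 °C, then kinetic protonation of the enolate from the exo face (t-BuOH quench).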